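The ratio I reckoned with was electrophile used per nucleophile charged.

    nucleophile + acid set free ⇌ protonated nucleophile, settled at all times (K1 = 5000 /M)
    electrophile + nucleophile → acid set free + target (k2 = 11.4 /M/h)
    target ⇌ isomer of the product (K3 = 0.176, k3 = 0.130 /h)
    electrophile + acid set free → side product (k4 = 2.22 /M/h)

electrophile 0.093 M; time 4.0 d

1. the equivalents of nucleophile at which the part of the electrophile that has reacted at 4.0 d is just 70%

Let N be the nucleophile charged, in M. The count needs no rate. Each nucleophile makes one target with one electrophile and sets free one acid, and that acid can take one more electrophile into side product, so used electrophile cannot pass two per nucleophile charged, and I call that limit the cap. Reaching 70% therefore takes at least one nucleophile for every two electrophile used, the floor charge 0.350 equiv.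

The second way asks whether 4.0 d suffices. I took the first stretch as short, since 0.943 h is far less than the run: in it one nucleophile in two becomes target and the other holds the acid as protonated nucleophile. That leaves a gap g, the cap less the electrophile used, which at the floor charge is 0.0488 M. From then on I took free nucleophile and free acid as steady, which makes two side steps go with each target step. K1 ties free nucleophile and free acid together, and the use of electrophile goes as its concentration times the square root of g. Holding electrophile at the geometric mean of its values over this stretch, 0.0463 M, the square root of g falls linearly and reaches zero at 110 h. That is longer than the run, so at the floor charge a gap of 7.54 × 10⁻⁴ M stays open. Closing it lifts my charge to 0.354 equiv. My charge stands just above the floor charge.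

The forecast gave 0.4 equiv, higher than mine, on the ground that “the slow remaining conversion runs mainly through the acid side reaction”.

The run gave 0.376 equiv, which is 1.07 times the floor charge. At 4.00 d, 0.343% of the charged nucleophile was still free. At that charge the cap stands at 75.2% of the electrophile charged, and at 12.0 d the flask had used 75.1% of it.

Its constants were drawn at random within sensible limits; the result is computed.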